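(The numbers in the tables stem from a simulated flask for substances that don't exist; the scatter is artificial.)

Reckoned in mol per litre, the quick number for alder and oak starts from a budget, since each portion of reagent is spent once.

| setting | grey | teal | alder | oak |
|---|---|---|---|---|
| substrate | 0.020 M | 0.020 M | 0.020 M | 0.020 M |
| partner | 0.020 M | 0.031 M | 0.0140 M | 0.0140 M |
| reagent | 0.022 M | 0.022 M | 0.0220 M | 0.0220 M |
| protic impurity | 2 mM | 2 mM | 2.00 mM | 2.00 mM |
| temperature | 22 °C | 37 °C | 25 °C | 33 °C |
| remark | run made earlier | run made earlier |  |  |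
| time |  |  | 2.5 min | 2.5 min |

| run | time / s | open intermediate / % | target / % | side product / % | substrate / % |
|---|---|---|---|---|---|
| grey | 12.0 | 2.9 | 0.5 | 0 | 96.6 |
| grey | 25.0 | 5.1 | 0 | 0 | 94.6 |
| grey | 40.0 | 6.9 | 0.9 | 0 | 93.2 |
| grey | 50.0 | 7.5 | 0.3 | 0.2 | 91.2 |
| grey | 60.0 | 8.4 | 1.1 | 0.1 | 90.7 |
| grey | 80.0 | 9.2 | 1.5 | 0.5 | 89.8 |
| grey | 90.0 | 9.3 | 1.9 | 0.1 | 88.7 |
| teal | 10.0 | 5.5 | 0.4 | 0.2 | 94.1 |
| teal | 15.0 | 5.8 | 0.8 | 0 | 93.2 |
| teal | 20.0 | 7.1 | 0.5 | 0.4 | 92.6 |
| teal | 30.0 | 7.2 | 1.6 | 0.7 | 90.7 |
| teal | 40.0 | 7.1 | 1.6 | 0.3 | 90.1 |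
| teal | 50.0 | 6.6 | 2.1 | 0.7 | 90.3 |

(readings scatter by 0.3 percentage points)

- in percentages every species weighs as the substrate in it: one side product counts as two

- which of these there is most of at the end, counted by the substrate in it, alder (target / side product / substrate / open intermediate)
- which of these there is most of at the end, counted by the substrate in it, oak (target / side product / substrate / open intermediate)
- amount of the one of these that there is most of at the end, in percent of the substrate charged, alder
- amount of the one of these that there is most of at the end, in percent of the substrate charged, oak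

Grey ends its readings with 88.7% of substrate and teal with 90.3%. In both flasks the reagent net of protic impurity, 0.0200 M and 0.0200 M, faces at least as much partner, 0.020 M and 0.031 M. The reckoning here reads the stall as reagent taken up by partner and impurity. Alder and oak hold 0.00600 M beyond that: this is the reagent surplus, c(reagent) − c(protic impurity) − c(partner), with partner the limiting reagent of that pair. The surplus equals 30.0% of the substrate charge, so this budget puts alder and oak, at 2.5 min, at 70.0% of substrate or higher.

The pace is a rough reading: grey loses 3.40% of its substrate in 12.0 s. Scaled to the surplus and carried over 2.5 min, that pace takes a further 12.8% from grey's last level, which puts alder near 75.9%. Teal's pace, at 37 °C, gives 26.6% of that 30.0%, so oak, at 33 °C, is put close to 70.0%.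

Your forecast also names substrate for both flasks, but at 88.5% for alder and 89% for oak, reading the stall as “a fast, mildly exothermic reversible opening”. The two reckonings part there.

The flasks give substrate as the largest holding in both, 79.2% in alder and 71.8% in oak, so the forecast stands 9.3 percentage points and 17 points too high.

    substrate + reagent → open intermediate (k = 0.180 M⁻¹ s⁻¹, Ea = 63.0 kJ mol⁻¹)
    2 second intermediate → homo product (k = 0.130 M⁻¹ s⁻¹, Ea = 37.0 kJ mol⁻¹)
    open intermediate + second intermediate → target (k = 0.380 M⁻¹ s⁻¹, Ea = 38.0 kJ mol⁻¹)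
    reagent + protic impurity → quenched reagent (k = 4.50 M⁻¹ s⁻¹, Ea = 45.0 kJ mol⁻¹)
    open intermediate → decomposed reagent (k = 2.00 × 10⁻⁴ s⁻¹, Ea = 93.0 kJ mol⁻¹)
    reagent + partner → second intermediate (k = 1.60 M⁻¹ s⁻¹, Ea = 61.0 kJ mol⁻¹)
    substrate + target → side product (k = 0.190 M⁻¹ s⁻¹, Ea = 58.0 kJ mol⁻¹)
    (constants at 25 °C)

Oak has lost 28.2% of its substrate against a surplus worth 30.0%, with 8.94% of its reagent still free. The same oak with reagent held at its charge ends at 29.0% of substrate, so the using up of reagent is the main reason oak stands at 71.8%.

A neighbour of oak with 0.088 M of reagent has a surplus of 0.0720 M, which is 360% of the substrate charge, so nearly all the substrate should go. It ends with 3.98% of substrate and 57.6% of open intermediate.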